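**Plan**

- Numbering: ring A is the phenol ring (C1 side chain, C3 ether oxygen, C4 methyl, C6 OH) and ring B the second ring (C1' oxygen, C3' methyl, C6' side chain); each chain is C7(H)(CH3)-C8-C9-C10=C11(CH3)2.
- Feature used: each ring is bonded to a methyl-bearing stereocenter (C1-C7, C6'-C7') and the alkene carbon C10 (C10') lies three atoms beyond it, so each half is a latent 4-arylpentanal, the product of arylating a homoallylic alcohol with relay of palladium to the carbinol carbon.
- Retrosynthesis: cut C10=C11 and C10'=C11' (Wittig) and the phenol protecting group; then cut C1-C7 and C6'-C7' together, giving a diaryl ether bis(boronic acid) and two molecules of (E)-pent-3-en-1-ol; then cut the ring A C3-O bond (copper-catalysed etherification) into two pieces that both come from 2-bromo-5-methylphenol.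
- Forward: both rings are bought, not built; the diaryl ether is assembled first, the two five-carbon chains are attached in one operation, each chain is completed by olefination, and the MOM group is removed last.
- Stereochemistry: both S centers come from catalyst control, the (S)-pyridine-oxazoline ligand on palladium selecting the alkene face of the E-alkenol in each migratory insertion; no later step touches the benzylic centers.

Key step: step 6

Remark: the facial sense in step 6 is assigned from the usual insertion model for pyridine-oxazoline Pd-aryl complexes (alkene cis to the oxazoline, C3 substituent turned away from tert-butyl), which predicts S at both centers from the (S)-ligand and the E-alkenol; if the sense proved opposite, the (R)-ligand would be used and nothing else would change.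

Remark: the twofold steps 4, 6 and 7 are run to full conversion with excess reagent, so the singly reacted species are treated as transient and are not numbered.

**Route**

Step 1
Reactants: 1 2-bromo-5-methylphenol
Product: 2 2-bromo-4-iodo-5-methylphenol
Conditions: NIS (1.05 equiv), TsOH·H2O (10 mol%), MeCN, 0 °C to rt
Reagents that add atoms: N-iodosuccinimide, O=C1CCC(=O)N1I
Why: Electrophilic aromatic iodination with NIS under acid catalysis should go para to the hydroxyl group, because the only other activated position is wedged between OH and CH3.

Step 2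
Reactants: 2 2-bromo-4-iodo-5-methylphenol
Product: 3 1-bromo-5-iodo-2-(methoxymethoxy)-4-methylbenzene
Conditions: MOMCl (1.5 equiv), i-Pr2NEt (2 equiv), CH2Cl2, 0 °C to rt
Reagents that add atoms: chloromethyl methyl ether, COCCl
Why: O-Alkylation of the phenol with MOMCl and a hindered amine base (Williamson-type etherification) gives an acetal ether that tolerates base, organolithium reagents and the neutral oxidative coupling, and that later supports the ortho-lithio species by chelation.

Step 3
Reactants: 3 1-bromo-5-iodo-2-(methoxymethoxy)-4-methylbenzene; 1 2-bromo-5-methylphenol (1.2 equiv)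
Product: 4 1-bromo-5-(2-bromo-5-methylphenoxy)-2-(methoxymethoxy)-4-methylbenzene
Conditions: CuI (10 mol%), picolinic acid (20 mol%), K3PO4 (2 equiv), DMSO, 80 °C
Reagents that add atoms: none
Why: Ullmann-type diaryl ether synthesis with CuI and picolinic acid couples phenols with ortho-substituted aryl iodides at 80 °C, where insertion of monovalent copper into C-I should be much faster than into the two electron-rich, ortho-oxygenated C-Br bonds.

Step 4
Reactants: 4 1-bromo-5-(2-bromo-5-methylphenoxy)-2-(methoxymethoxy)-4-methylbenzene
Product: 7 [2-(5-borono-4-(methoxymethoxy)-2-methylphenoxy)-4-methylphenyl]boronic acid, via dilithio diaryl ether 5 (not isolated), via dilithium bis(triisopropoxyborate) 6 (not isolated)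
Conditions: n-BuLi (2.3 equiv), THF, -78 °C; B(OiPr)3 (3 equiv), -78 °C to rt; aq NH4Cl then 1 M HCl to pH 5, 0 °C
Reagents that add atoms: triisopropyl borate, CC(C)OB(OC(C)C)OC(C)C; water, O
Why: Bromine-lithium exchange at both aryl bromides is fast at -78 °C (helped on ring A by the MOM oxygens), and trapping each aryllithium with B(OiPr)3 followed by mildly acidic hydrolysis is the standard lithiation-borylation route to arylboronic acids, which the MOM ether should survive.

Step 5
Reactants: 8 pent-3-yn-1-ol
Product: 9 (E)-pent-3-en-1-ol
Conditions: Na (3 equiv), liquid NH3, THF, -33 °C; solid NH4Cl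
Reagents that add atoms: none
Why: Dissolving-metal reduction of the internal alkyne goes through a vinyl radical anion that is protonated in its trans form, so the E-alkene is expected and the alcohol is untouched.

Step 6
Reactants: 7 [2-(5-borono-4-(methoxymethoxy)-2-methylphenoxy)-4-methylphenyl]boronic acid; 9 (E)-pent-3-en-1-ol (6 equiv)
Product: 10 (4S)-4-{2-[4-(methoxymethoxy)-2-methyl-5-((2S)-5-oxopentan-2-yl)phenoxy]-4-methylphenyl}pentanal
Conditions: Pd(MeCN)2(OTs)2 (12 mol%), Cu(OTf)2 (12 mol%), (S)-4-tert-butyl-2-[5-(trifluoromethyl)pyridin-2-yl]-4,5-dihydrooxazole (26 mol%), 3 Å molecular sieves, O2 (1 atm), DMF, rt, slow addition of 7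
Reagents that add atoms: none
Why: Each C-B bond transmetalates to cationic divalent palladium bearing the pyridine-oxazoline ligand, the E-alkene of 9 inserts into the Pd-aryl bond with the aryl group going to C4 of the alkenol (the later C7 or C7'), and repeated beta-hydride elimination and reinsertion carry palladium from C3 to C1, where elimination at the carbinol carbon gives the enol and hence the aldehyde while O2 with Cu(OTf)2 returns the Pd-H intermediate to the active divalent state. The closest known reaction type is the enantioselective redox-relay oxidative Heck arylation of acyclic homoallylic alcohols with arylboronic acids, used here twice on one substrate and with ortho-oxygenated aryl groups. No ring is closed; only the C1-C7 and C6'-C7' bonds form. Each stereocenter is set in the migratory insertion under ligand control: the alkene sits cis to the oxazoline, its C3 substituent turns away from the tert-butyl group, and with E geometry this exposes the face of C4 that gives S, so both centers should be S, and two independent catalyst-controlled events should move most of the minor-enantiomer error into the separable S,R and R,S diastereomers. The step needs site selectivity (aryl to C4, not C3), secured by polarisation of the alkene by the homoallylic hydroxyl group and by the electron-poor CF3-substituted ligand, and a one-way walk toward oxygen, secured by irreversible carbonyl formation. Because 7 is the limiting partner, 9 is used in excess and 7 is added slowly to hold back homocoupling and protodeboronation.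

Step 7
Reactants: 10 (4S)-4-{2-[4-(methoxymethoxy)-2-methyl-5-((2S)-5-oxopentan-2-yl)phenoxy]-4-methylphenyl}pentanal; 11 isopropyltriphenylphosphonium iodide (3 equiv)
Product: 13 1-(methoxymethoxy)-5-methyl-2-[(2S)-6-methylhept-5-en-2-yl]-4-{5-methyl-2-[(2S)-6-methylhept-5-en-2-yl]phenoxy}benzene, via isopropylidenetriphenylphosphorane 12 (not isolated)
Conditions: 11, n-BuLi (2.9 equiv), THF, 0 °C; then 10, -78 °C to rt
Reagents that add atoms: none
Why: Wittig olefination of both aldehydes with the non-stabilised isopropylidene ylide gives the two trisubstituted alkenes without any E/Z question, and the benzylic stereocenters, being gamma to the carbonyl groups, cannot epimerise under the basic conditions.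

Step 8
Reactants: 13 1-(methoxymethoxy)-5-methyl-2-[(2S)-6-methylhept-5-en-2-yl]-4-{5-methyl-2-[(2S)-6-methylhept-5-en-2-yl]phenoxy}benzene
Product: 14 5-methyl-2-[(2S)-6-methylhept-5-en-2-yl]-4-{5-methyl-2-[(2S)-6-methylhept-5-en-2-yl]phenoxy}phenol (CNP0354307.1)
Conditions: 2 M aq HCl (cat.), MeOH, 40 °C
Reagents that add atoms: none
Why: Acid-catalysed methanolysis of the MOM acetal (acetal exchange) frees the phenol, while dilute acid at 40 °C should leave the isolated trisubstituted alkenes and the benzylic centers unchanged.

**Compound list**

1 | 2-bromo-5-methylphenol | Cc1ccc(Br)c(O)c1 | starting material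
2 | 2-bromo-4-iodo-5-methylphenol | Cc1cc(O)c(Br)cc1I | intermediate
3 | 1-bromo-5-iodo-2-(methoxymethoxy)-4-methylbenzene | COCOc1cc(C)c(I)cc1Br | intermediate
4 | 1-bromo-5-(2-bromo-5-methylphenoxy)-2-(methoxymethoxy)-4-methylbenzene | COCOc1cc(C)c(Oc2cc(C)ccc2Br)cc1Br | intermediate
5 | dilithio diaryl ether (both Br of 4 replaced by Li) | COCOc1cc(C)c(Oc2cc(C)ccc2[Li])cc1[Li] | intermediate
6 | dilithium bis(triisopropoxyborate) of the diaryl ether | COCOc1cc(C)c(Oc2cc(C)ccc2[B-](OC(C)C)(OC(C)C)OC(C)C)cc1[B-](OC(C)C)(OC(C)C)OC(C)C.[Li+].[Li+] | intermediate
7 | [2-(5-borono-4-(methoxymethoxy)-2-methylphenoxy)-4-methylphenyl]boronic acid | COCOc1cc(C)c(Oc2cc(C)ccc2B(O)O)cc1B(O)O | intermediate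
8 | pent-3-yn-1-ol | CC#CCCO | starting material
9 | (E)-pent-3-en-1-ol | C/C=C/CCO | intermediate
10 | (4S)-4-{2-[4-(methoxymethoxy)-2-methyl-5-((2S)-5-oxopentan-2-yl)phenoxy]-4-methylphenyl}pentanal | COCOc1cc(C)c(Oc2cc(C)ccc2[C@@H](C)CCC=O)cc1[C@@H](C)CCC=O | intermediate
11 | isopropyltriphenylphosphonium iodide | CC(C)[P+](c1ccccc1)(c1ccccc1)c1ccccc1.[I-] | starting material
12 | isopropylidenetriphenylphosphorane | CC(C)=P(c1ccccc1)(c1ccccc1)c1ccccc1 | intermediate
13 | 1-(methoxymethoxy)-5-methyl-2-[(2S)-6-methylhept-5-en-2-yl]-4-{5-methyl-2-[(2S)-6-methylhept-5-en-2-yl]phenoxy}benzene | COCOc1cc(C)c(Oc2cc(C)ccc2[C@@H](C)CCC=C(C)C)cc1[C@@H](C)CCC=C(C)C | intermediate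
14 | 5-methyl-2-[(2S)-6-methylhept-5-en-2-yl]-4-{5-methyl-2-[(2S)-6-methylhept-5-en-2-yl]phenoxy}phenol | CC(C)=CCC[C@H](C)c1cc(Oc2cc(C)ccc2[C@@H](C)CCC=C(C)C)c(C)cc1O | target

**Count and risks**

Total step count: 8. Longest linear sequence: 7 steps (steps 1, 2, 3, 4, 6, 7, 8 from compound 1); step 5 is a one-step side branch.

Steps most likely to fail:

1. Step 6. What may go wrong: aryl delivery to C3 instead of C4 with these electron-rich, ortho-oxygenated aryl groups, and protodeboronation or oxidative homocoupling of the limiting bis(boronic acid), each loss counted twice. Fallback: from 7, a twofold Hayashi-Miyaura conjugate addition to ethyl (E)-but-2-enoate (Rh(acac)(C2H4)2 with the BINAP antipode that the accepted face model assigns to the S products, dioxane/H2O, 100 °C) should give the (S,S)-bis(3-arylbutanoate) diethyl ester F1. Reduction with LiAlH4 in THF should give the (S,S)-bis(3-arylbutan-1-ol) diol F2, and TsCl with pyridine should give the ditosylate F3. Coupling of F3 with 2-methylprop-1-enylmagnesium bromide under Li2CuCl4 catalysis in THF should then give 13 directly, so the route is rejoined at 13 and steps 6 and 7 are bypassed.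

2. Step 3. What may go wrong: copper insertion into a C-Br bond of the bromophenol or of the product, leading to oligomeric ethers, and slow coupling at the hindered iodide. Fallback: from 3, selective iodine-magnesium exchange (i-PrMgCl·LiCl, THF, -20 °C), then B(OMe)3 and aqueous work-up, should give [5-bromo-4-(methoxymethoxy)-2-methylphenyl]boronic acid F4. A Chan-Lam coupling of F4 with phenol 1 (Cu(OAc)2, pyridine, 4 Å molecular sieves, CH2Cl2, air, rt), to which aryl bromides are inert, should then give 4.

3. Step 4. What may go wrong: incomplete twofold exchange, butylation of an aryllithium by 1-bromobutane, protodeboronation or MOM loss during the acidic hydrolysis, and loss of the polar product on isolation. Fallback: from 4, a twofold Miyaura borylation (Pd(dppf)Cl2, bis(pinacolato)diboron, KOAc, dioxane, 90 °C) should give the chromatographable bis(pinacol boronate) F5. Oxidative removal of pinacol (NaIO4, NH4OAc, acetone/H2O, rt) should then give 7.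

**Further compounds**

F1 | step 6 | (S,S)-bis(3-arylbutanoate) diethyl ester: ethyl (3S)-3-{2-[5-((2S)-4-ethoxy-4-oxobutan-2-yl)-4-(methoxymethoxy)-2-methylphenoxy]-4-methylphenyl}butanoate | COCOc1cc(C)c(Oc2cc(C)ccc2[C@@H](C)CC(=O)OCC)cc1[C@@H](C)CC(=O)OCC
F2 | step 6 | (S,S)-bis(3-arylbutan-1-ol) diol: (3S)-3-{2-[5-((2S)-4-hydroxybutan-2-yl)-4-(methoxymethoxy)-2-methylphenoxy]-4-methylphenyl}butan-1-ol | COCOc1cc(C)c(Oc2cc(C)ccc2[C@@H](C)CCO)cc1[C@@H](C)CCO
F3 | step 6 | ditosylate of F2 | COCOc1cc(C)c(Oc2cc(C)ccc2[C@@H](C)CCOS(=O)(=O)c3ccc(C)cc3)cc1[C@@H](C)CCOS(=O)(=O)c4ccc(C)cc4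
F4 | step 3 | [5-bromo-4-(methoxymethoxy)-2-methylphenyl]boronic acid | COCOc1cc(C)c(B(O)O)cc1Br
F5 | step 4 | bis(pinacol boronate) of the diaryl ether (both Br of 4 replaced by 4,4,5,5-tetramethyl-1,3,2-dioxaborolan-2-yl) | COCOc1cc(C)c(Oc2cc(C)ccc2B3OC(C)(C)C(C)(C)O3)cc1B4OC(C)(C)C(C)(C)O4
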